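**Plan**

1. Labels: ring A = central dihydrobenzofuran; ring B = outer dihydrobenzofuran, joined through its C-5 to C-3 of ring A; ring T = oxolane, joined through its C-4 to C-4 of ring A. Atoms are named by standard locant and ring (for example C-3a of ring A); ring T is numbered as the final oxolane, so that its C-2, C-3, C-4 and C-5 are the γ-carbon, β-carbon, α-carbon and carbonyl carbon of the lactone that precedes it. All phenols are carried as benzyl ethers; Ar4 = 4-(benzyloxy)phenyl, Ar35 = 3,5-bis(benzyloxy)phenyl, RB = (2R,3R)-7-(benzyloxy)-3-Ar35-2-Ar4-2,3-dihydro-1-benzofuran-5-yl.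
2. Enabling feature: the benzene of ring A carries three contiguous substituents (the ring oxygen on C-7a, C-3 on C-3a, and C-4 of ring T on C-4), which is what an α-aroyl lactone (α-carbon = C-4 of ring T, ketone carbon = C-3 of ring A) leaves on inserting across a 3-alkoxyaryne.
3. Cuts, in retrosynthetic order: ten O–benzyl bonds; the aryl bond at C-5 of ring T; the O-1 to C-2 and C-2 to C-3 bonds of ring A; the bond from C-4 of ring T to C-4 of ring A together with the C-3a to C-3 bond of ring A (aryne acyl-alkylation); the acyl bond between the lactone α-carbon and the ring B acid; the aryl bond at C-3 of ring T; the C-3 to C-2 bond of ring B.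
4. Forward: the lactone (future ring T) and the ring B acid are made separately and joined by C-acylation; the aryne insertion stitches in the benzene of ring A; ring A is closed by a [4+1] annulation; the lactone α-carbon is inverted; the lactone becomes the oxolane; the benzyl groups are removed.
5. Stereochemistry: C-2 of ring T by Noyori transfer hydrogenation; C-3 of ring T by conjugate addition anti to the C-2 aryl group; C-3 of ring B by enantioselective dirhodium C–H insertion and C-2 of ring B by equilibration to trans; C-3 and C-2 of ring A by substrate control from the trans-lactone; C-4 of ring T by kinetic protonation; C-5 of ring T by attack anti to the C-4 substituent.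

Key step: step 18

Remark: the SMILES is taken as the definition of the target (ring B is a 7-hydroxy-2,3-dihydrobenzofuran-5-yl unit), and Rh2(R-PTAD)4 is assumed to be the catalyst antipode that gives the 3R configuration at C-3 of ring B in step 11 (otherwise its mirror image is used).

**Route**

Step 1
Reactants: 1 4-(4-hydroxyphenyl)-4-oxobutanoic acid
Product: 2 benzyl 4-[4-(benzyloxy)phenyl]-4-oxobutanoate
Conditions: BnBr (2.3 equiv), K2CO3, DMF, 60 °C
Reagents that add atoms: benzyl bromide, BrCc1ccccc1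
Why: Williamson etherification of the phenol and alkylation of the carboxylate should occur in one operation, the benzyl ester being lost again as benzyl alcohol in step 2.

Step 2
Reactants: 2 benzyl 4-[4-(benzyloxy)phenyl]-4-oxobutanoate
Product: 4 (5S)-5-[4-(benzyloxy)phenyl]oxolan-2-one, via hydroxy ester 3 (not isolated)
Conditions: RuCl[(S,S)-TsDPEN](p-cymene) (1 mol %), HCO2H–Et3N (5:2), EtOAc, 40 °C; then pyridinium 4-toluenesulfonate (cat.), PhMe, 40 °C
Reagents that add atoms: none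
Why: Noyori asymmetric transfer hydrogenation of the aryl ketone with the (S,S)-configured catalyst should deliver hydride to one enantiotopic face and set the carbinol centre (future C-2 of ring T) as S, and the γ-hydroxy ester closes to the lactone under mild acid catalysis that should not ionise the 4-alkoxybenzylic C–O bond.

Step 3
Reactants: 4 (5S)-5-[4-(benzyloxy)phenyl]oxolan-2-one
Product: 6 (5S)-5-[4-(benzyloxy)phenyl]furan-2(5H)-one, via selenide 5 (not isolated)
Conditions: LiN(iPr)2, THF, −78 °C; PhSeBr; then 30% H2O2, pyridine, CH2Cl2, 0 °C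
Reagents that add atoms: none
Why: α-selenenylation of the lactone enolate followed by oxidation and syn elimination of the selenoxide should introduce the 3,4-double bond without touching the γ-stereocentre.

Step 4
Reactants: 7 1,3-bis(benzyloxy)-5-bromobenzene
Product: 8 [3,5-bis(benzyloxy)phenyl]magnesium bromide (titrated THF solution kept under argon)
Conditions: Mg turnings, THF, 40 °C
Reagents that add atoms: magnesium, [Mg]
Why: insertion of magnesium into the aryl C–Br bond (Grignard reagent formation) should be uneventful for this electron-rich bromide, whose benzyl ethers are inert to the reagent, and one titrated batch serves both steps that need this aryl nucleophile (steps 5 and 8).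

Step 5
Reactants: 6 (5S)-5-[4-(benzyloxy)phenyl]furan-2(5H)-one; 8 [3,5-bis(benzyloxy)phenyl]magnesium bromide
Product: 10 (4R,5S)-4-Ar35-5-Ar4-oxolan-2-one, via silyl ketene acetal 9 (not isolated)
Conditions: 8, CuBr·SMe2 (10 mol %), Me3SiCl, THF, −78 °C; 1 M HCl
Reagents that add atoms: none
Why: the Me3SiCl-accelerated copper-catalysed conjugate addition of the aryl Grignard reagent should take place on the butenolide face anti to the γ-aryl group, setting C-3 of ring T as R and giving the 4,5-trans lactone after hydrolysis of the silyl ketene acetal.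

Step 6
Reactants: 11 5-bromo-2,3-dihydroxybenzaldehyde
Product: 12 3-(benzyloxy)-5-bromo-2-hydroxybenzaldehyde
Conditions: NaH (2.1 equiv), DMF, 0 °C; BnBr (1.0 equiv), rt; 1 M HCl
Reagents that add atoms: benzyl bromide, BrCc1ccccc1
Why: Williamson alkylation of the dianion should occur at the 3-oxide, the more nucleophilic site because the 2-oxide is conjugated with and chelated to the formyl group.

Step 7
Reactants: 12 3-(benzyloxy)-5-bromo-2-hydroxybenzaldehyde; 13 1-(benzyloxy)-4-(chloromethyl)benzene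
Product: 14 3-(benzyloxy)-2-{[4-(benzyloxy)phenyl]methoxy}-5-bromobenzaldehyde
Conditions: K2CO3, KI (cat.), DMF, 60 °C
Reagents that add atoms: none
Why: Williamson etherification of the remaining phenol installs the 4-(benzyloxy)benzyl group whose methylene carbon becomes C-2 of ring B.

Step 8
Reactants: 14 3-(benzyloxy)-2-{[4-(benzyloxy)phenyl]methoxy}-5-bromobenzaldehyde; 8 [3,5-bis(benzyloxy)phenyl]magnesium bromide
Product: 15 [3-(benzyloxy)-2-{[4-(benzyloxy)phenyl]methoxy}-5-bromophenyl](Ar35)methanol (racemic)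
Conditions: 8 (THF solution), 14, THF, −78 → 0 °C; aq. NH4Cl
Reagents that add atoms: none
Why: Grignard addition to the aldehyde at low temperature should leave the aryl bromide intact, and the carbinol centre is removed by oxidation in the next step.

Step 9
Reactants: 15 [3-(benzyloxy)-2-{[4-(benzyloxy)phenyl]methoxy}-5-bromophenyl](Ar35)methanol
Product: 16 [3-(benzyloxy)-2-{[4-(benzyloxy)phenyl]methoxy}-5-bromophenyl](Ar35)methanone
Conditions: Dess–Martin periodinane, CH2Cl2, rt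
Reagents that add atoms: none
Why: Dess–Martin oxidation of the benzhydrol should give the diaryl ketone under neutral conditions.

Step 10
Reactants: 16 [3-(benzyloxy)-2-{[4-(benzyloxy)phenyl]methoxy}-5-bromophenyl](Ar35)methanone
Product: 17 hydrazone of ketone 16 (E/Z mixture)
Conditions: N2H4·H2O (excess), AcOH (cat.), EtOH, 80 °C
Reagents that add atoms: hydrazine, NN
Why: acid-catalysed condensation with excess hydrazine should give the N-unsubstituted hydrazone, the precursor of the diaryldiazomethane.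

Step 11
Reactants: 17 hydrazone of ketone 16
Product: 19 (2S,3R)-7-(benzyloxy)-3-Ar35-2-Ar4-5-bromo-2,3-dihydro-1-benzofuran (2,3-cis), via diazoalkane 18 (not isolated)
Conditions: MnO2, CH2Cl2, 0 °C, filtration; then Rh2(R-PTAD)4 (1 mol %), CH2Cl2, 0 °C
Reagents that add atoms: none
Why: MnO2 dehydrogenates the hydrazone to the diaryldiazomethane, whose dirhodium carbene inserts into a benzylic C–H bond of the neighbouring ArCH2–O group (1,5 C–H insertion of a donor/donor carbene); the chiral carboxylate ligands choose the carbene face and the enantiotopic hydrogen, setting C-3 of ring B as R in the kinetically formed 2,3-cis dihydrobenzofuran.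

Step 12
Reactants: 19 (2S,3R)-7-(benzyloxy)-3-Ar35-2-Ar4-5-bromo-2,3-dihydro-1-benzofuran
Product: 20 (2R,3R)-7-(benzyloxy)-3-Ar35-2-Ar4-5-bromo-2,3-dihydro-1-benzofuran (2,3-trans)
Conditions: CF3CO2H, CH2Cl2, 0 °C → rt
Reagents that add atoms: none
Why: reversible acid-induced opening of the bond from the ring oxygen to C-2 of ring B, which gives the 4-alkoxybenzyl cation, and reclosure should equilibrate C-2 to the more stable 2,3-trans isomer (2R) while C-3 is untouched.

Step 13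
Reactants: 20 (2R,3R)-7-(benzyloxy)-3-Ar35-2-Ar4-5-bromo-2,3-dihydro-1-benzofuran
Product: 22 RB–CO2H [(2R,3R)-7-(benzyloxy)-3-Ar35-2-Ar4-2,3-dihydro-1-benzofuran-5-carboxylic acid], via aryllithium 21 (not isolated)
Conditions: nBuLi, THF, −78 °C; CO2; 1 M HCl
Reagents that add atoms: carbon dioxide, O=C=O
Why: bromine–lithium exchange at −78 °C and carboxylation of the aryllithium should give the ring B acid without disturbing the benzylic stereocentres.

Step 14
Reactants: 23 3,5-bis(benzyloxy)phenol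
Product: 24 3,5-bis(benzyloxy)phenyl N-isopropylcarbamate
Conditions: iPrNCO, Et3N (cat.), CH2Cl2, rt
Reagents that add atoms: isopropyl isocyanate, CC(C)N=C=O
Why: addition of the phenol to the isocyanate gives the N-isopropyl carbamate, a strong ortho-directing group that can later be removed under mild base.

Step 15
Reactants: 24 3,5-bis(benzyloxy)phenyl N-isopropylcarbamate
Product: 27 3,5-bis(benzyloxy)-2-(trimethylsilyl)phenyl N-isopropylcarbamate, via N-silyl carbamate 25 (not isolated), via disilyl carbamate 26 (not isolated)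
Conditions: tBuMe2SiOTf, TMEDA, Et2O, 0 °C → rt; nBuLi, TMEDA, −78 °C; Me3SiCl, −78 °C → rt; aq. NaHSO4
Reagents that add atoms: chlorotrimethylsilane, C[Si](C)(C)Cl
Why: after transient N-silylation the carbamate directs ortho-lithiation to the position flanked by the carbamate and a benzyloxy group (directed ortho-metalation), Me3SiCl quenches the aryllithium and the N-silyl group is lost on acidic work-up.

Step 16
Reactants: 27 3,5-bis(benzyloxy)-2-(trimethylsilyl)phenyl N-isopropylcarbamate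
Product: 29 3,5-bis(benzyloxy)-2-(trimethylsilyl)phenyl trifluoromethanesulfonate, via silyl phenol 28 (not isolated)
Conditions: DBU, Et2NH, MeCN, 40 °C; then PhNTf2, rt
Reagents that add atoms: N-phenylbis(trifluoromethanesulfonimide), O=S(=O)(N(c1ccccc1)S(=O)(=O)C(F)(F)F)C(F)(F)F
Why: DBU-induced loss of isopropyl isocyanate, trapped by Et2NH as a urea, frees the phenoxide, which is triflated in the same flask to give the aryne precursor.

Step 17
Reactants: 22 RB–CO2H; 10 (4R,5S)-4-Ar35-5-Ar4-oxolan-2-one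
Product: 31 (4R,5S)-3-(RB-carbonyl)-4-Ar35-5-Ar4-oxolan-2-one (α-carbon stereolabile), via acyl imidazole 30 (not isolated)
Conditions: 22, CDI, THF, rt; 10, LiN(SiMe3)2 (2.2 equiv), THF, −78 °C, then 30, −78 → −20 °C; aq. NH4Cl
Reagents that add atoms: none
Why: Claisen-type C-acylation of the lithium enolate of the lactone by the acyl imidazole joins the two fragments, the second equivalent of base storing the product as its stabilised enolate; the α-carbon (future C-4 of ring T) is stereolabile and needs no control.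

Step 18
Reactants: 31 (4R,5S)-3-(RB-carbonyl)-4-Ar35-5-Ar4-oxolan-2-one; 29 3,5-bis(benzyloxy)-2-(trimethylsilyl)phenyl trifluoromethanesulfonate
Product: 33 (3R,4R,5S)-3-[3,5-bis(benzyloxy)-2-(RB-carbonyl)phenyl]-4-Ar35-5-Ar4-oxolan-2-one (3,4-trans), via aryne 32 (not isolated)
Conditions: CsF (3 equiv), MeCN, 80 °C
Reagents that add atoms: none
Why: Fluoride removes the trimethylsilyl group of 29 and triflate departs to give aryne 32, and the caesium enolate of 31 attacks the aryne carbon meta to the flanking benzyloxy group (future C-4 of ring A) because the aryl anion developing at the neighbouring carbon (future C-3a) is stabilised inductively by that oxygen substituent. The aryl anion adds to the adjacent aroyl ketone to give a benzocyclobutenoxide, whose fragmentation moves the ring B aroyl group onto C-3a and leaves an aryl-stabilised lactone enolate, so that the bond from C-4 of ring T to C-4 of ring A and the bond from C-3a to C-3 of ring A form in one operation. The closest known reaction type is the acyl-alkylation of arynes by β-keto esters, here with an α-substituted β-keto lactone. No ring of the target is closed in this step. The new stereocentre at C-4 of ring T is not final: under the basic fluoride conditions the α-aryl lactone should equilibrate to the 3,4-trans isomer (3R in lactone numbering), so that the neighbouring β-aryl centre controls it thermodynamically; this is the isomer wanted for the closure of ring A, and the centre is inverted in step 24. The selectivities needed are the regiochemistry of addition to the aryne, secured by the 3-alkoxy group, and capture of the aryl anion by the ketone in preference to the lactone carbonyl or a proton, favoured by the non-enolisable and more electrophilic ketone and by the aprotic medium.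

Step 19
Reactants: 33 (3R,4R,5S)-3-[3,5-bis(benzyloxy)-2-(RB-carbonyl)phenyl]-4-Ar35-5-Ar4-oxolan-2-one
Product: 34 (3R,4R,5S)-3-[5-(benzyloxy)-3-hydroxy-2-(RB-carbonyl)phenyl]-4-Ar35-5-Ar4-oxolan-2-one
Conditions: MgBr2·OEt2 (3 equiv), PhMe–Et2O, 80 °C; 1 M HCl
Reagents that add atoms: none
Why: magnesium chelated between the ketone oxygen and the ortho ether oxygen should activate only that benzyl ether for cleavage by bromide, freeing the phenol on the future C-7a of ring A while the nine other benzyl ethers stay.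

Step 20
Reactants: 34 (3R,4R,5S)-3-[5-(benzyloxy)-3-hydroxy-2-(RB-carbonyl)phenyl]-4-Ar35-5-Ar4-oxolan-2-one
Product: 35 (3R,4R,5S)-3-{5-(benzyloxy)-3-hydroxy-2-[hydroxy(RB)methyl]phenyl}-4-Ar35-5-Ar4-oxolan-2-one (carbinol epimers)
Conditions: NaBH4, THF–MeOH, 0 °C
Reagents that add atoms: none
Why: borohydride reduction of the ortho-hydroxy diaryl ketone should give the benzhydrol without touching the lactone at 0 °C, and the new carbinol centre becomes trigonal again in step 23.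

Step 21
Reactants: 35 (3R,4R,5S)-3-{5-(benzyloxy)-3-hydroxy-2-[hydroxy(RB)methyl]phenyl}-4-Ar35-5-Ar4-oxolan-2-one
Product: 36 (3R,4R,5S)-3-{5-(benzyloxy)-3-hydroxy-2-[(RB)(4-methylbenzenesulfonyl)methyl]phenyl}-4-Ar35-5-Ar4-oxolan-2-one (epimers at the sulfonyl carbon)
Conditions: 4-MeC6H4SO2H (2 equiv), CH2Cl2, rt
Reagents that add atoms: 4-methylbenzenesulfinic acid, Cc1ccc(S(=O)O)cc1
Why: the electron-rich ortho-hydroxybenzhydrol ionises under the acidity of the sulfinic acid and the sulfinate adds through sulfur, giving a stable sulfone that releases the ortho-quinone methide on treatment with base.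

Step 22
Reactants: 13 1-(benzyloxy)-4-(chloromethyl)benzene
Product: 37 1-{[4-(benzyloxy)phenyl]methyl}thiolan-1-ium tetrafluoroborate
Conditions: tetrahydrothiophene, NaBF4, acetone, rt
Reagents that add atoms: tetrahydrothiophene, C1CCSC1; sodium tetrafluoroborate, [Na+].F[B-](F)(F)F
Why: S-alkylation of the sulfide by the reactive 4-alkoxybenzyl chloride, driven by precipitation of NaCl, gives the sulfonium salt that serves as the one-carbon partner carrying the aryl group of C-2 of ring A.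

Step 23
Reactants: 36 sulfone (3R,4R,5S)-3-{5-(benzyloxy)-3-hydroxy-2-[(RB)(4-methylbenzenesulfonyl)methyl]phenyl}-4-Ar35-5-Ar4-oxolan-2-one; 37 1-{[4-(benzyloxy)phenyl]methyl}thiolan-1-ium tetrafluoroborate
Product: 39 (3R,4R,5S)-3-[(2S,3S)-6-(benzyloxy)-2-Ar4-3-(RB)-2,3-dihydro-1-benzofuran-4-yl]-4-Ar35-5-Ar4-oxolan-2-one (lactone 3,4-trans), via ortho-quinone methide 38 (not isolated)
Conditions: Cs2CO3 (3.5 equiv), CH2Cl2, 0 °C → rt
Reagents that add atoms: none
Why: Cs2CO3 expels sulfinate from the phenoxide of 36 to give ortho-quinone methide 38 and converts 37 into its ylide, which adds to the exocyclic carbon (future C-3 of ring A) and is then displaced from the new benzylic carbon (future C-2 of ring A) by the phenoxide with loss of tetrahydrothiophene ([4+1] annulation of a sulfur ylide with an ortho-quinone methide), closing ring A by 5-exo-tet O-alkylation as the 2,3-trans isomer; the ylide should approach the face of 38 opposite the C-3 aryl group of ring T, which the trans-lactone on C-4 of ring A holds over the other face, setting C-3 of ring A as S and thereby C-2 as S.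

Step 24
Reactants: 39 (3R,4R,5S)-3-[(2S,3S)-6-(benzyloxy)-2-Ar4-3-(RB)-2,3-dihydro-1-benzofuran-4-yl]-4-Ar35-5-Ar4-oxolan-2-one
Product: 41 (3S,4R,5S)-3-[(2S,3S)-6-(benzyloxy)-2-Ar4-3-(RB)-2,3-dihydro-1-benzofuran-4-yl]-4-Ar35-5-Ar4-oxolan-2-one (lactone 3,4-cis), via lithium enolate 40 (not isolated)
Conditions: LiN(iPr)2, THF, −78 → −40 °C; 2,6-di-tert-butyl-4-methylphenol, −78 °C; aq. NH4Cl
Reagents that add atoms: none
Why: deprotonation at the lactone α-carbon (C-4 of ring T) gives the planar aryl-conjugated lactone enolate, and the bulky phenol should deliver the proton to the face opposite the C-3 aryl group of ring T (kinetic protonation), which places the ring A substituent cis to that aryl group and inverts C-4 of ring T to the required S configuration.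

Step 25
Reactants: 41 (3S,4R,5S)-3-[(2S,3S)-6-(benzyloxy)-2-Ar4-3-(RB)-2,3-dihydro-1-benzofuran-4-yl]-4-Ar35-5-Ar4-oxolan-2-one
Product: 42 (3S,4R,5S)-3-[(2S,3S)-6-(benzyloxy)-2-Ar4-3-(RB)-2,3-dihydro-1-benzofuran-4-yl]-4-Ar35-5-Ar4-oxolan-2-ol (anomers)
Conditions: iBu2AlH, CH2Cl2, −78 °C; aq. KNaC4H4O6
Reagents that add atoms: none
Why: iBu2AlH adds once to the lactone at −78 °C and the aluminium hemiacetal survives until work-up, giving the lactol under non-basic conditions that should leave the 3,4-cis centre at C-4 of ring T untouched.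

Step 26
Reactants: 42 (3S,4R,5S)-3-[(2S,3S)-6-(benzyloxy)-2-Ar4-3-(RB)-2,3-dihydro-1-benzofuran-4-yl]-4-Ar35-5-Ar4-oxolan-2-ol
Product: 43 (3S,4R,5S)-2-(benzenesulfonyl)-3-[(2S,3S)-6-(benzyloxy)-2-Ar4-3-(RB)-2,3-dihydro-1-benzofuran-4-yl]-4-Ar35-5-Ar4-oxolane (anomers)
Conditions: PhSO2H, CaCl2, CH2Cl2, rt
Reagents that add atoms: benzenesulfinic acid, O=S(O)c1ccccc1
Why: exchange of the anomeric hydroxyl for benzenesulfinate through the ring T oxocarbenium ion gives the anomeric sulfone, a stable precursor of that ion under mild Lewis acid activation.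

Step 27
Reactants: 43 anomeric sulfone (3S,4R,5S)-2-(benzenesulfonyl)-3-[(2S,3S)-6-(benzyloxy)-2-Ar4-3-(RB)-2,3-dihydro-1-benzofuran-4-yl]-4-Ar35-5-Ar4-oxolane; 44 1-(benzyloxy)-4-bromobenzene
Product: 47 (2S,3R,4S,5R)-4-[(2S,3S)-6-(benzyloxy)-2-Ar4-3-(RB)-2,3-dihydro-1-benzofuran-4-yl]-3-Ar35-2,5-bis(Ar4)oxolane (deca-O-benzyl ether of 48), via aryl Grignard reagent 45 (not isolated), via diarylzinc 46 (not isolated)
Conditions: 44, Mg, THF; ZnBr2 (0.5 equiv), THF, rt; then 43, THF, 0 °C → rt; aq. NH4Cl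
Reagents that add atoms: none
Why: zinc- and magnesium-assisted ionisation of the anomeric sulfone regenerates the oxocarbenium ion, and the arylzinc reagent should attack C-5 of ring T from the face anti to the ring A substituent on C-4 (inside attack on the envelope that keeps the C-3 aryl group pseudoequatorial), setting C-5 as R with the 4,5-trans and 2,5-cis relationships of the target.

Step 28
Reactants: 47 deca-O-benzyl ether of 48
Product: 48 target (structure as defined by the SMILES)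
Conditions: H2 (1 atm), Pd(OH)2/C, THF–MeOH, rt
Reagents that add atoms: none
Why: hydrogenolysis cleaves the ten aryl benzyl ethers under neutral conditions, under which the more slowly reacting benzylic C–O bonds of rings A, B and T and their acid-labile stereocentres should survive.

**Compound list**

1 | 4-(4-hydroxyphenyl)-4-oxobutanoic acid | O=C(O)CCC(=O)c1ccc(O)cc1 | starting material
2 | benzyl 4-[4-(benzyloxy)phenyl]-4-oxobutanoate | O=C(CCC(=O)c1ccc(OCc9ccccc9)cc1)OCc9ccccc9 | intermediate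
3 | benzyl (4S)-4-[4-(benzyloxy)phenyl]-4-hydroxybutanoate | O=C(CC[C@H](O)c1ccc(OCc9ccccc9)cc1)OCc9ccccc9 | intermediate
4 | (5S)-5-[4-(benzyloxy)phenyl]oxolan-2-one | O=C1CC[C@@H](c2ccc(OCc9ccccc9)cc2)O1 | intermediate
5 | (5S)-5-[4-(benzyloxy)phenyl]-3-(phenylselanyl)oxolan-2-one (epimers at the α-carbon) | O=C1C([Se]c3ccccc3)C[C@@H](c2ccc(OCc9ccccc9)cc2)O1 | intermediate
6 | (5S)-5-[4-(benzyloxy)phenyl]furan-2(5H)-one | O=C1C=C[C@@H](c2ccc(OCc9ccccc9)cc2)O1 | intermediate
7 | 1,3-bis(benzyloxy)-5-bromobenzene | Brc1cc(OCc9ccccc9)cc(OCc9ccccc9)c1 | starting material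
8 | [3,5-bis(benzyloxy)phenyl]magnesium bromide | Br[Mg]c1cc(OCc9ccccc9)cc(OCc9ccccc9)c1 | intermediate
9 | {[(4R,5S)-4-Ar35-5-Ar4-4,5-dihydrofuran-2-yl]oxy}trimethylsilane | C[Si](C)(C)OC1=C[C@H](c2cc(OCc9ccccc9)cc(OCc9ccccc9)c2)[C@@H](c2ccc(OCc9ccccc9)cc2)O1 | intermediate
10 | (4R,5S)-4-Ar35-5-Ar4-oxolan-2-one (4,5-trans) | O=C1C[C@H](c2cc(OCc9ccccc9)cc(OCc9ccccc9)c2)[C@@H](c2ccc(OCc9ccccc9)cc2)O1 | intermediate
11 | 5-bromo-2,3-dihydroxybenzaldehyde | O=Cc1cc(Br)cc(O)c1O | starting material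
12 | 3-(benzyloxy)-5-bromo-2-hydroxybenzaldehyde | O=Cc1cc(Br)cc(OCc9ccccc9)c1O | intermediate
13 | 1-(benzyloxy)-4-(chloromethyl)benzene | ClCc1ccc(OCc9ccccc9)cc1 | starting material
14 | 3-(benzyloxy)-2-{[4-(benzyloxy)phenyl]methoxy}-5-bromobenzaldehyde | O=Cc1cc(Br)cc(OCc9ccccc9)c1OCc1ccc(OCc9ccccc9)cc1 | intermediate
15 | [3-(benzyloxy)-2-{[4-(benzyloxy)phenyl]methoxy}-5-bromophenyl](Ar35)methanol (racemic) | OC(c1cc(Br)cc(OCc9ccccc9)c1OCc1ccc(OCc9ccccc9)cc1)c1cc(OCc9ccccc9)cc(OCc9ccccc9)c1 | intermediate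
16 | [3-(benzyloxy)-2-{[4-(benzyloxy)phenyl]methoxy}-5-bromophenyl](Ar35)methanone | O=C(c1cc(Br)cc(OCc9ccccc9)c1OCc1ccc(OCc9ccccc9)cc1)c1cc(OCc9ccccc9)cc(OCc9ccccc9)c1 | intermediate
17 | hydrazone of ketone 16 (E/Z mixture) | NN=C(c1cc(Br)cc(OCc9ccccc9)c1OCc1ccc(OCc9ccccc9)cc1)c1cc(OCc9ccccc9)cc(OCc9ccccc9)c1 | intermediate
18 | 1-(benzyloxy)-3-[(Ar35)(diazo)methyl]-2-{[4-(benzyloxy)phenyl]methoxy}-5-bromobenzene | [N-]=[N+]=C(c1cc(Br)cc(OCc9ccccc9)c1OCc1ccc(OCc9ccccc9)cc1)c1cc(OCc9ccccc9)cc(OCc9ccccc9)c1 | intermediate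
19 | (2S,3R)-7-(benzyloxy)-3-Ar35-2-Ar4-5-bromo-2,3-dihydro-1-benzofuran (2,3-cis) | Brc1cc(OCc9ccccc9)c2c(c1)[C@@H](c1cc(OCc9ccccc9)cc(OCc9ccccc9)c1)[C@@H](c1ccc(OCc9ccccc9)cc1)O2 | intermediate
20 | (2R,3R)-7-(benzyloxy)-3-Ar35-2-Ar4-5-bromo-2,3-dihydro-1-benzofuran (2,3-trans) | Brc1cc(OCc9ccccc9)c2c(c1)[C@@H](c1cc(OCc9ccccc9)cc(OCc9ccccc9)c1)[C@H](c1ccc(OCc9ccccc9)cc1)O2 | intermediate
21 | RB–Li [(2R,3R)-7-(benzyloxy)-3-Ar35-2-Ar4-2,3-dihydro-1-benzofuran-5-yl]lithium | [Li]c1cc(OCc9ccccc9)c2c(c1)[C@@H](c1cc(OCc9ccccc9)cc(OCc9ccccc9)c1)[C@H](c1ccc(OCc9ccccc9)cc1)O2 | intermediate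
22 | RB–CO2H, (2R,3R)-7-(benzyloxy)-3-Ar35-2-Ar4-2,3-dihydro-1-benzofuran-5-carboxylic acid | O=C(O)c1cc(OCc9ccccc9)c2c(c1)[C@@H](c1cc(OCc9ccccc9)cc(OCc9ccccc9)c1)[C@H](c1ccc(OCc9ccccc9)cc1)O2 | intermediate
23 | 3,5-bis(benzyloxy)phenol | Oc1cc(OCc9ccccc9)cc(OCc9ccccc9)c1 | starting material
24 | 3,5-bis(benzyloxy)phenyl N-isopropylcarbamate | CC(C)NC(=O)Oc1cc(OCc9ccccc9)cc(OCc9ccccc9)c1 | intermediate
25 | 3,5-bis(benzyloxy)phenyl N-(tert-butyldimethylsilyl)-N-isopropylcarbamate | CC(C)N(C(=O)Oc1cc(OCc9ccccc9)cc(OCc9ccccc9)c1)[Si](C)(C)C(C)(C)C | intermediate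
26 | 3,5-bis(benzyloxy)-2-(trimethylsilyl)phenyl N-(tert-butyldimethylsilyl)-N-isopropylcarbamate | CC(C)N(C(=O)Oc1cc(OCc9ccccc9)cc(OCc9ccccc9)c1[Si](C)(C)C)[Si](C)(C)C(C)(C)C | intermediate
27 | 3,5-bis(benzyloxy)-2-(trimethylsilyl)phenyl N-isopropylcarbamate | CC(C)NC(=O)Oc1cc(OCc9ccccc9)cc(OCc9ccccc9)c1[Si](C)(C)C | intermediate
28 | 3,5-bis(benzyloxy)-2-(trimethylsilyl)phenol | Oc1cc(OCc9ccccc9)cc(OCc9ccccc9)c1[Si](C)(C)C | intermediate
29 | 3,5-bis(benzyloxy)-2-(trimethylsilyl)phenyl trifluoromethanesulfonate | C[Si](C)(C)c1c(OCc9ccccc9)cc(OCc9ccccc9)cc1OS(=O)(=O)C(F)(F)F | intermediate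
30 | RB–CO–imidazol-1-yl (acyl imidazole of 22) | O=C(n1ccnc1)c1cc(OCc9ccccc9)c2c(c1)[C@@H](c1cc(OCc9ccccc9)cc(OCc9ccccc9)c1)[C@H](c1ccc(OCc9ccccc9)cc1)O2 | intermediate
31 | (4R,5S)-3-(RB-carbonyl)-4-Ar35-5-Ar4-oxolan-2-one (α-carbon stereolabile) | O=C(c1cc(OCc9ccccc9)c2c(c1)[C@@H](c1cc(OCc9ccccc9)cc(OCc9ccccc9)c1)[C@H](c1ccc(OCc9ccccc9)cc1)O2)C1[C@H](c2cc(OCc9ccccc9)cc(OCc9ccccc9)c2)[C@@H](c2ccc(OCc9ccccc9)cc2)OC1=O | intermediate
32 | 3,5-bis(benzyloxy)benzyne (1,2-didehydro) | C1#CC(OCc9ccccc9)=CC(OCc9ccccc9)=C1 | intermediate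
33 | (3R,4R,5S)-3-[3,5-bis(benzyloxy)-2-(RB-carbonyl)phenyl]-4-Ar35-5-Ar4-oxolan-2-one (3,4-trans) | O(Cc9ccccc9)c1cc(OCc9ccccc9)cc([C@H]2[C@H](c3cc(OCc9ccccc9)cc(OCc9ccccc9)c3)[C@@H](c3ccc(OCc9ccccc9)cc3)OC2=O)c1C(=O)c1cc(OCc9ccccc9)c2c(c1)[C@@H](c1cc(OCc9ccccc9)cc(OCc9ccccc9)c1)[C@H](c1ccc(OCc9ccccc9)cc1)O2 | intermediate
34 | (3R,4R,5S)-3-[5-(benzyloxy)-3-hydroxy-2-(RB-carbonyl)phenyl]-4-Ar35-5-Ar4-oxolan-2-one | Oc1cc(OCc9ccccc9)cc([C@H]2[C@H](c3cc(OCc9ccccc9)cc(OCc9ccccc9)c3)[C@@H](c3ccc(OCc9ccccc9)cc3)OC2=O)c1C(=O)c1cc(OCc9ccccc9)c2c(c1)[C@@H](c1cc(OCc9ccccc9)cc(OCc9ccccc9)c1)[C@H](c1ccc(OCc9ccccc9)cc1)O2 | intermediate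
35 | (3R,4R,5S)-3-{5-(benzyloxy)-3-hydroxy-2-[hydroxy(RB)methyl]phenyl}-4-Ar35-5-Ar4-oxolan-2-one (carbinol epimers) | Oc1cc(OCc9ccccc9)cc([C@H]2[C@H](c3cc(OCc9ccccc9)cc(OCc9ccccc9)c3)[C@@H](c3ccc(OCc9ccccc9)cc3)OC2=O)c1C(O)c1cc(OCc9ccccc9)c2c(c1)[C@@H](c1cc(OCc9ccccc9)cc(OCc9ccccc9)c1)[C@H](c1ccc(OCc9ccccc9)cc1)O2 | intermediate
36 | (3R,4R,5S)-3-{5-(benzyloxy)-3-hydroxy-2-[(RB)(4-methylbenzenesulfonyl)methyl]phenyl}-4-Ar35-5-Ar4-oxolan-2-one (epimers at the sulfonyl carbon) | Oc1cc(OCc9ccccc9)cc([C@H]2[C@H](c3cc(OCc9ccccc9)cc(OCc9ccccc9)c3)[C@@H](c3ccc(OCc9ccccc9)cc3)OC2=O)c1C(c1cc(OCc9ccccc9)c2c(c1)[C@@H](c1cc(OCc9ccccc9)cc(OCc9ccccc9)c1)[C@H](c1ccc(OCc9ccccc9)cc1)O2)S(=O)(=O)c1ccc(C)cc1 | intermediate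
37 | 1-{[4-(benzyloxy)phenyl]methyl}thiolan-1-ium tetrafluoroborate | F[B-](F)(F)F.C1CC[S+](Cc2ccc(OCc9ccccc9)cc2)C1 | intermediate
38 | (3R,4R,5S)-3-[3-(benzyloxy)-5-oxo-6-(RB-methylidene)cyclohexa-1,3-dien-1-yl]-4-Ar35-5-Ar4-oxolan-2-one (ortho-quinone methide) | O=C1C=C(OCc9ccccc9)C=C([C@H]2[C@H](c3cc(OCc9ccccc9)cc(OCc9ccccc9)c3)[C@@H](c3ccc(OCc9ccccc9)cc3)OC2=O)C1=Cc1cc(OCc9ccccc9)c2c(c1)[C@@H](c1cc(OCc9ccccc9)cc(OCc9ccccc9)c1)[C@H](c1ccc(OCc9ccccc9)cc1)O2 | intermediate
39 | (3R,4R,5S)-3-[(2S,3S)-6-(benzyloxy)-2-Ar4-3-(RB)-2,3-dihydro-1-benzofuran-4-yl]-4-Ar35-5-Ar4-oxolan-2-one (lactone 3,4-trans) | O(Cc9ccccc9)c1ccc([C@H]2Oc3cc(OCc9ccccc9)cc([C@H]4[C@H](c5cc(OCc9ccccc9)cc(OCc9ccccc9)c5)[C@@H](c5ccc(OCc9ccccc9)cc5)OC4=O)c3[C@@H]2c2cc(OCc9ccccc9)c3c(c2)[C@@H](c2cc(OCc9ccccc9)cc(OCc9ccccc9)c2)[C@H](c2ccc(OCc9ccccc9)cc2)O3)cc1 | intermediate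
40 | lithium enolate of 39 (lactone α-carbon trigonal) | O(Cc9ccccc9)c1ccc([C@H]2Oc3cc(OCc9ccccc9)cc(C4[C@H](c5cc(OCc9ccccc9)cc(OCc9ccccc9)c5)[C@@H](c5ccc(OCc9ccccc9)cc5)OC=4O[Li])c3[C@@H]2c2cc(OCc9ccccc9)c3c(c2)[C@@H](c2cc(OCc9ccccc9)cc(OCc9ccccc9)c2)[C@H](c2ccc(OCc9ccccc9)cc2)O3)cc1 | intermediate
41 | (3S,4R,5S)-3-[(2S,3S)-6-(benzyloxy)-2-Ar4-3-(RB)-2,3-dihydro-1-benzofuran-4-yl]-4-Ar35-5-Ar4-oxolan-2-one (lactone 3,4-cis) | O(Cc9ccccc9)c1ccc([C@H]2Oc3cc(OCc9ccccc9)cc([C@@H]4[C@H](c5cc(OCc9ccccc9)cc(OCc9ccccc9)c5)[C@@H](c5ccc(OCc9ccccc9)cc5)OC4=O)c3[C@@H]2c2cc(OCc9ccccc9)c3c(c2)[C@@H](c2cc(OCc9ccccc9)cc(OCc9ccccc9)c2)[C@H](c2ccc(OCc9ccccc9)cc2)O3)cc1 | intermediate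
42 | (3S,4R,5S)-3-[(2S,3S)-6-(benzyloxy)-2-Ar4-3-(RB)-2,3-dihydro-1-benzofuran-4-yl]-4-Ar35-5-Ar4-oxolan-2-ol (anomers) | O(Cc9ccccc9)c1ccc([C@H]2Oc3cc(OCc9ccccc9)cc([C@@H]4[C@H](c5cc(OCc9ccccc9)cc(OCc9ccccc9)c5)[C@@H](c5ccc(OCc9ccccc9)cc5)OC4O)c3[C@@H]2c2cc(OCc9ccccc9)c3c(c2)[C@@H](c2cc(OCc9ccccc9)cc(OCc9ccccc9)c2)[C@H](c2ccc(OCc9ccccc9)cc2)O3)cc1 | intermediate
43 | (3S,4R,5S)-2-(benzenesulfonyl)-3-[(2S,3S)-6-(benzyloxy)-2-Ar4-3-(RB)-2,3-dihydro-1-benzofuran-4-yl]-4-Ar35-5-Ar4-oxolane (anomers) | O(Cc9ccccc9)c1ccc([C@H]2Oc3cc(OCc9ccccc9)cc([C@@H]4[C@H](c5cc(OCc9ccccc9)cc(OCc9ccccc9)c5)[C@@H](c5ccc(OCc9ccccc9)cc5)OC4S(=O)(=O)c6ccccc6)c3[C@@H]2c2cc(OCc9ccccc9)c3c(c2)[C@@H](c2cc(OCc9ccccc9)cc(OCc9ccccc9)c2)[C@H](c2ccc(OCc9ccccc9)cc2)O3)cc1 | intermediate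
44 | 1-(benzyloxy)-4-bromobenzene | Brc1ccc(OCc9ccccc9)cc1 | starting material
45 | [4-(benzyloxy)phenyl]magnesium bromide | Br[Mg]c1ccc(OCc9ccccc9)cc1 | intermediate
46 | bis[4-(benzyloxy)phenyl]zinc | c1cc(OCc9ccccc9)ccc1[Zn]c1ccc(OCc9ccccc9)cc1 | intermediate
47 | (2S,3R,4S,5R)-4-[(2S,3S)-6-(benzyloxy)-2-Ar4-3-(RB)-2,3-dihydro-1-benzofuran-4-yl]-3-Ar35-2,5-bis(Ar4)oxolane (deca-O-benzyl ether of 48) | O(Cc9ccccc9)c1ccc([C@H]2Oc3cc(OCc9ccccc9)cc([C@@H]4[C@H](c5cc(OCc9ccccc9)cc(OCc9ccccc9)c5)[C@@H](c5ccc(OCc9ccccc9)cc5)O[C@H]4c4ccc(OCc9ccccc9)cc4)c3[C@@H]2c2cc(OCc9ccccc9)c3c(c2)[C@@H](c2cc(OCc9ccccc9)cc(OCc9ccccc9)c2)[C@H](c2ccc(OCc9ccccc9)cc2)O3)cc1 | intermediate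
48 | (2S,3R,4S,5R)-3-(3,5-dihydroxyphenyl)-2,5-bis(4-hydroxyphenyl)-4-{(2S,3S)-6-hydroxy-2-(4-hydroxyphenyl)-3-[(2R,3R)-3-(3,5-dihydroxyphenyl)-7-hydroxy-2-(4-hydroxyphenyl)-2,3-dihydro-1-benzofuran-5-yl]-2,3-dihydro-1-benzofuran-4-yl}oxolane | Oc1ccc([C@H]2Oc3cc(O)cc([C@@H]4[C@H](c5cc(O)cc(O)c5)[C@@H](c5ccc(O)cc5)O[C@H]4c4ccc(O)cc4)c3[C@@H]2c2cc(O)c3c(c2)[C@@H](c2cc(O)cc(O)c2)[C@H](c2ccc(O)cc2)O3)cc1 | target

**Summary**

Total step count: 28.
Longest linear sequence: 19 steps (steps 6–13, 17–21 and 23–28); steps 1–5, 14–16 and 22 are side branches.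

**Steps most likely to fail**

Step 18. The hindered tertiary enolate of 31 may add to the aryne more slowly than the aryne is consumed in other ways. The aryl anion may also be protonated (plain α-arylation) or add to the lactone carbonyl instead of the ketone. The fallback forms the two bonds one after the other and does not use the aryne. It sets out from 7, 20 and 10. Vilsmeier–Haack formylation of 7 (POCl3, DMF) should give 2,4-bis(benzyloxy)-6-bromobenzaldehyde F1. Aryllithium 21, made from 20 as in step 13, adds to F1 to give the carbinol [2,4-bis(benzyloxy)-6-bromophenyl](RB)methanol F2. Dess–Martin oxidation gives the bromo ketone [2,4-bis(benzyloxy)-6-bromophenyl](RB)methanone F3, in which the bond from C-3a to C-3 of ring A is already in place. Palladium-catalysed α-arylation of the lithium enolate of lactone 10 with F3 (Pd2(dba)3, P(tBu)3, LiN(SiMe3)2, PhMe) then forms the bond from C-4 of ring T to C-4 of ring A. After equilibration at the lactone α-carbon the route is rejoined at 33.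

Step 23. The ylide may add to both faces of the ortho-quinone methide if the shielding by the C-3 aryl group of ring T is weak, so that ring A also forms with both of its stereocentres inverted; some 2,3-cis closure is also possible. The fallback replaces substrate control by reagent control. It sets out from 13 and 36. Chloride 13 is converted with trans-2,5-dimethylthiolane and NaBF4 into the twofold-symmetric sulfonium salt 1-{[4-(benzyloxy)phenyl]methyl}-trans-2,5-dimethylthiolan-1-ium tetrafluoroborate F4. Under the conditions of step 23 its ylide should fix the configuration of the benzylic carbon that becomes C-2 of ring A, as in chiral sulfide-mediated benzylidene transfer, and through the trans-selective ring closure that of C-3. The sulfide antipode is chosen so that it reinforces the substrate bias, and the route is rejoined at 39.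

Step 24. Deprotonation at the crowded lactone α-carbon may be incomplete, the proton may be delivered to both faces, or the cis-lactone may revert to trans during work-up. The fallback separates enolate formation from protonation and makes the protonation reagent-controlled. It sets out from 39. The enolate (LiN(iPr)2, THF, −78 °C) is silylated with Me3SiCl to the ketene silyl acetal {[(4S,5S)-3-[(2S,3S)-6-(benzyloxy)-2-Ar4-3-(RB)-2,3-dihydro-1-benzofuran-4-yl]-4-Ar35-5-Ar4-4,5-dihydrofuran-2-yl]oxy}trimethylsilane F5, which is isolated by non-aqueous work-up. It is then protonated at −78 °C in toluene by the 1:1 complex of (R)-BINOL and SnCl4 (a Lewis acid-assisted chiral Brønsted acid; the BINOL antipode is chosen to match the substrate bias). The route is rejoined at 41, which is reduced at once as in step 25.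

**Further compounds**

F1 | step 18 | 2,4-bis(benzyloxy)-6-bromobenzaldehyde | O=Cc1c(Br)cc(OCc9ccccc9)cc1OCc9ccccc9
F2 | step 18 | [2,4-bis(benzyloxy)-6-bromophenyl](RB)methanol (carbinol epimers) | OC(c1c(Br)cc(OCc9ccccc9)cc1OCc9ccccc9)c1cc(OCc9ccccc9)c2c(c1)[C@@H](c1cc(OCc9ccccc9)cc(OCc9ccccc9)c1)[C@H](c1ccc(OCc9ccccc9)cc1)O2
F3 | step 18 | [2,4-bis(benzyloxy)-6-bromophenyl](RB)methanone | O=C(c1c(Br)cc(OCc9ccccc9)cc1OCc9ccccc9)c1cc(OCc9ccccc9)c2c(c1)[C@@H](c1cc(OCc9ccccc9)cc(OCc9ccccc9)c1)[C@H](c1ccc(OCc9ccccc9)cc1)O2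
F4 | step 23 | 1-{[4-(benzyloxy)phenyl]methyl}-trans-2,5-dimethylthiolan-1-ium tetrafluoroborate (one enantiomer, drawn without its configuration) | F[B-](F)(F)F.CC1CCC(C)[S+]1Cc1ccc(OCc9ccccc9)cc1
F5 | step 24 | {[(4S,5S)-3-[(2S,3S)-6-(benzyloxy)-2-Ar4-3-(RB)-2,3-dihydro-1-benzofuran-4-yl]-4-Ar35-5-Ar4-4,5-dihydrofuran-2-yl]oxy}trimethylsilane | O(Cc9ccccc9)c1ccc([C@H]2Oc3cc(OCc9ccccc9)cc(C4[C@H](c5cc(OCc9ccccc9)cc(OCc9ccccc9)c5)[C@@H](c5ccc(OCc9ccccc9)cc5)OC=4O[Si](C)(C)C)c3[C@@H]2c2cc(OCc9ccccc9)c3c(c2)[C@@H](c2cc(OCc9ccccc9)cc(OCc9ccccc9)c2)[C@H](c2ccc(OCc9ccccc9)cc2)O3)cc1
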